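**Plan**
- Retrosynthesis cuts C3–CH2N (Mannich), N1–CH3, and then N1–C2 of the pyrrole ring, which leads back to an N-mesyl 2-(2,2-dibromovinyl)anilide.
- The anilide is cut further at the C2=C3 double bond (dibromoolefination of an aldehyde) and at the aryl C–N bond (nitration, reduction).
- Enabling feature: C2 carries bromine next to N1, so a gem-dibromovinyl group ortho to the nitrogen already holds C3, C2, the bromine that stays and one bromine that can leave.
- Forward: the benzene ring is bought with both bromines in place; the pyrrole ring is the only ring formed and closes by N1–C2 bond formation; N-methyl and the C3 side chain follow.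
- The target has no stereocentre; only regiochemistry matters, and it is fixed by the starting material and the nitration.

Key step: step 5

Remark: the target is taken as the free base, so the hydroiodide formed in the last step is neutralised during work-up.

**Step 1**
Reactants: 1 3,4-dibromobenzaldehyde
Product: 2 4,5-dibromo-2-nitrobenzaldehyde
Conditions: fuming HNO3, conc. H2SO4, 0 °C to rt
Reagents that add atoms: nitric acid, O[N+](=O)[O-]
Why: Electrophilic aromatic nitration: the C3 bromine directs para to C6 and the other ortho site C2 is flanked by two substituents, so the nitro group should enter ortho to the formyl group, which tolerates cold mixed acid.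

**Step 2**
Reactants: 2 4,5-dibromo-2-nitrobenzaldehyde; 3 carbon tetrabromide
Product: 4 1,2-dibromo-4-(2,2-dibromovinyl)-5-nitrobenzene
Conditions: PPh3, CH2Cl2, 0 °C to rt
Reagents that add atoms: none
Why: Ramirez dibromoolefination (first stage of the Corey–Fuchs sequence): the ylide Ph3P=CBr2 formed from CBr4 and PPh3 undergoes a Wittig reaction with the electron-poor aldehyde, and at 0 °C PPh3 leaves the nitro group and the aryl bromides alone.

**Step 3**
Reactants: 4 1,2-dibromo-4-(2,2-dibromovinyl)-5-nitrobenzene
Product: 5 4,5-dibromo-2-(2,2-dibromovinyl)aniline
Conditions: Fe powder, AcOH, EtOH, 80 °C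
Reagents that add atoms: none
Why: Béchamp-type dissolving-metal reduction of the nitro group, chosen over catalytic hydrogenation because iron in acetic acid does not cleave aryl or vinylic C–Br bonds.

**Step 4**
Reactants: 5 4,5-dibromo-2-(2,2-dibromovinyl)aniline
Product: 6 N-[4,5-dibromo-2-(2,2-dibromovinyl)phenyl]methanesulfonamide
Conditions: MsCl, pyridine, CH2Cl2, 0 °C to rt
Reagents that add atoms: methanesulfonyl chloride, CS(=O)(=O)Cl
Why: N-Sulfonylation of a primary aniline, which should stop at the monosulfonamide because the electron-poor nitrogen is weakly nucleophilic and pyridine is too weak a base to drive a second sulfonylation.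

**Step 5**
Reactants: 6 N-[4,5-dibromo-2-(2,2-dibromovinyl)phenyl]methanesulfonamide
Product: 8 2,5,6-tribromo-1-(methylsulfonyl)indole, via N-[4,5-dibromo-2-(bromoethynyl)phenyl]methanesulfonamide 7 (not isolated)
Conditions: Cs2CO3, DMF, 80 °C
Reagents that add atoms: none
Why: Cs2CO3 removes the sulfonamide proton, which the mesyl group and the dibromoaryl ring make acidic, and further base takes out the vinylic hydrogen in an anti elimination of HBr to give bromoalkyne 7; the nitrogen anion then adds to the bromine-bearing alkyne carbon and the C3 vinyl anion is protonated. The closest known reaction type is the metal-free, base- or fluoride-promoted cyclisation of N-sulfonyl 2-(2,2-dibromovinyl)anilines to 2-bromoindoles, and a direct addition–elimination at the dibromovinyl carbon would lead to the same product. The pyrrole ring closes 5-endo-dig through the new N1–C2 bond, the 4-exo alternative being far too strained. No stereocentre is formed. The step needs chemoselectivity, since one of four C–Br bonds must break: the two aryl bromides are inert without a transition metal, and once the ring is aromatic the C2 bromide is an unactivated heteroaryl bromide with no elimination path. The mesyl group should stay because carbonate in aprotic DMF does not attack sulfur.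

**Step 6**
Reactants: 8 2,5,6-tribromo-1-(methylsulfonyl)indole
Product: 10 2,5,6-tribromo-1-methylindole, via 2,5,6-tribromoindole 9 (not isolated)
Conditions: KOH (powdered), DMSO, rt; then MeI, rt
Reagents that add atoms: iodomethane, CI
Why: Hydroxide cleaves the N–S bond of the N-sulfonylindole (attack at sulfur with the tribromoindolide as leaving group) and the potassium indolide is then N-methylated by SN2 reaction with MeI under Heaney–Ley conditions, so the sensitive N–H 2-bromoindole never has to be isolated.

**Step 7**
Reactants: 10 2,5,6-tribromo-1-methylindole; 11 N,N-dimethylmethyleneiminium iodide (Eschenmoser's salt)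
Product: 12 2,5,6-tribromo-1-methylgramine
Conditions: MeCN, 60 °C; aq NaOH work-up
Reagents that add atoms: none
Why: Mannich reaction with a preformed iminium salt: electrophilic substitution takes place at C3, the only free and the most nucleophilic position of the N-methylindole, and the non-acidic medium avoids protodebromination at C2.

**Compound list**
1 | 3,4-dibromobenzaldehyde | O=Cc1ccc(Br)c(Br)c1 | starting material
2 | 4,5-dibromo-2-nitrobenzaldehyde | O=Cc1cc(Br)c(Br)cc1[N+](=O)[O-] | intermediate
3 | carbon tetrabromide | BrC(Br)(Br)Br | starting material
4 | 1,2-dibromo-4-(2,2-dibromovinyl)-5-nitrobenzene | [O-][N+](=O)c1cc(Br)c(Br)cc1C=C(Br)Br | intermediate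
5 | 4,5-dibromo-2-(2,2-dibromovinyl)aniline | Nc1cc(Br)c(Br)cc1C=C(Br)Br | intermediate
6 | N-[4,5-dibromo-2-(2,2-dibromovinyl)phenyl]methanesulfonamide | CS(=O)(=O)Nc1cc(Br)c(Br)cc1C=C(Br)Br | intermediate
7 | N-[4,5-dibromo-2-(bromoethynyl)phenyl]methanesulfonamide | CS(=O)(=O)Nc1cc(Br)c(Br)cc1C#CBr | intermediate
8 | 2,5,6-tribromo-1-(methylsulfonyl)indole | CS(=O)(=O)n1c(Br)cc2cc(Br)c(Br)cc21 | intermediate
9 | 2,5,6-tribromoindole | Brc1cc2cc(Br)c(Br)cc2[nH]1 | intermediate
10 | 2,5,6-tribromo-1-methylindole | Cn1c(Br)cc2cc(Br)c(Br)cc21 | intermediate
11 | N,N-dimethylmethyleneiminium iodide (Eschenmoser's salt) | C=[N+](C)C.[I-] | starting material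
12 | 2,5,6-tribromo-1-methylgramine | CN(C)Cc1c(Br)n(C)c2cc(Br)c(Br)cc12 | target

**Step count**
Total steps: 7. Longest linear sequence: 7 steps, from 1 to 12.

**Steps most likely to fail**

Step 1. The nitration may be unselective: attack at C5, which is ortho to the C4 bromine and meta to the formyl group, competes with attack at C6, and some oxidation of the aldehyde is possible. The fallback exchanges the meta-directing formyl group for an ortho/para-directing benzylic carbon before the nitro group is introduced. It sets out from 1: NaBH4 in MeOH should give (3,4-dibromophenyl)methanol F1, and Ac2O in pyridine converts it into 3,4-dibromobenzyl acetate F2. In F2 the benzylic carbon and the C3 bromine both direct to C6, so HNO3/H2SO4 at 0 °C should give 4,5-dibromo-2-nitrobenzyl acetate F3. Methanolysis with K2CO3 in MeOH then gives (4,5-dibromo-2-nitrophenyl)methanol F4, and MnO2 in CH2Cl2 oxidises it to the aldehyde, so the fallback comes back to the route at 2.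

Step 5. The nitrogen anion may attack the bromine of the bromoalkyne instead of its carbon, which would cost the C2 bromine, or the sequence may stall after the elimination. The fallback gives up the dibromovinyl closure and brings in the C2 bromine by deoxybromination of a lactam. It sets out from 5: hot aqueous H2SO4 (about 80 %, 90 °C) should hydrolyse the 1,1-dibromoalkene to the arylacetic acid, which lactamises onto the ortho amino group to give 5,6-dibromoindolin-2-one F5. POBr3 with imidazole in 1,2-dichloroethane at 80 °C then converts the lactam into the 2-bromoindole, so the fallback comes back to the route at 9, which is methylated at once with KOH and MeI in DMSO as in the second half of step 6.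

Step 7. Electrophilic substitution on the thrice-brominated indole may be too slow, and forcing it with heat or acid invites protodebromination or halogen migration at C2. The fallback installs the side chain in two stages through the aldehyde oxidation level. It sets out from 10: Vilsmeier–Haack formylation with POBr3 and DMF (the bromide reagent avoids bromine–chlorine exchange at C2) should give 2,5,6-tribromo-1-methylindole-3-carbaldehyde F6. Reductive amination with Me2NH and Ti(OiPr)4 in THF, followed by NaBH4 in MeOH at 0 °C, then gives the amine, so the fallback comes back to the route at 12.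

**Further compounds**
F1 | step 1 | (3,4-dibromophenyl)methanol | OCc1ccc(Br)c(Br)c1
F2 | step 1 | 3,4-dibromobenzyl acetate | CC(=O)OCc1ccc(Br)c(Br)c1
F3 | step 1 | 4,5-dibromo-2-nitrobenzyl acetate | CC(=O)OCc1cc(Br)c(Br)cc1[N+](=O)[O-]
F4 | step 1 | (4,5-dibromo-2-nitrophenyl)methanol | OCc1cc(Br)c(Br)cc1[N+](=O)[O-]
F5 | step 5 | 5,6-dibromoindolin-2-one | O=C1Cc2cc(Br)c(Br)cc2N1
F6 | step 7 | 2,5,6-tribromo-1-methylindole-3-carbaldehyde | O=Cc1c(Br)n(C)c2cc(Br)c(Br)cc12
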